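**Retrosynthetic overview**
- Target ⇒ (3R)-3-(3,4-dimethoxybenzyloxy) pseudo-ester: the last step cuts only an O–CH2Ar bond, so both C3–O bonds of the lactol are already in place.
- (3R)-pseudo-ester ⇒ racemic lactol + 3,4-dimethoxybenzyl alcohol: the key C–O disconnection, a catalytic enantioconvergent acylal formation that sets C3 (proposed new chiral Brønsted acid step).
- Racemic lactol ⇒ aryl iodide (hydroxycarbonylation; the lactone, the only ring made, closes here) ⇒ resorcinol dialdehyde (iodination) ⇒ resorcinol monoaldehyde (Vilsmeier formylation).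
- Resorcinol monoaldehyde ⇒ 3,5-bis(methoxymethoxy)benzaldehyde + (4E)-tetradeca-1,4-dien-3-one: directed ortho-lithiation and copper-catalysed 1,4-addition place the complete side chain between the two oxygens.
- Dienone ⇒ (2E)-dodec-2-enal + vinylmagnesium bromide, then MnO2. Ring order: benzene ring bought; lactone ring formed in step 7 and made single-handed in step 8.

Assumption: the C3 lactol is a pseudo-acid that opens to the achiral 2-formylbenzoate quickly in base and only slowly in cold, weakly acidic, amine-free media, so it is unveiled in the last step and never exposed to base afterwards.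

**Step 1**
Reactants: 1 (2E)-dodec-2-enal
Product: 2 (4E)-tetradeca-1,4-dien-3-ol (racemic)
Conditions: vinylMgBr (1.2 equiv), THF, −78 → 0 °C; sat. aq. NH4Cl
Reagents that add atoms: vinylmagnesium bromide, C=C[Mg]Br
Why: Grignard 1,2-addition to the enal carbonyl gives the bis-allylic alcohol; the carbinol centre is racemic and is erased in step 2, and the E-alkene is untouched.

**Step 2**
Reactants: 2 (4E)-tetradeca-1,4-dien-3-ol
Product: 3 (4E)-tetradeca-1,4-dien-3-one
Conditions: MnO2 (15 equiv), CH2Cl2, rt, 3 h; filtered and used at once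
Reagents that add atoms: none
Why: MnO2 oxidation of a doubly allylic alcohol is fast and neutral, which avoids acid-induced Nazarov or polymerisation chemistry of the sensitive divinyl ketone; no stereocentre remains.

**Step 3**
Reactants: 4 3,5-dihydroxybenzaldehyde
Product: 5 3,5-bis(methoxymethoxy)benzaldehyde
Conditions: NaH (2.4 equiv), MOMCl (2.5 equiv), DMF, 0 °C → rt
Reagents that add atoms: chloromethyl methyl ether, COCCl
Why: Williamson O-alkylation of both phenoxides installs MOM ethers, which are the ortho-directing groups for step 4 and are removed by aqueous acid.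

**Step 4**
Reactants: 5 3,5-bis(methoxymethoxy)benzaldehyde; 3 (4E)-tetradeca-1,4-dien-3-one
Product: 8 3,5-dihydroxy-4-[(4E)-3-oxotetradec-4-en-1-yl]benzaldehyde, via C4-lithiated lithium aminal alkoxide 6 (not isolated), via bis-MOM keto aldehyde 7 (not isolated)
Conditions: lithium 4-methylpiperazin-1-ide (1.1 equiv, from 1-methylpiperazine + n-BuLi), THF, −20 °C; n-BuLi (1.15 equiv), 0 °C, 1 h; MgBr2·OEt2 (1.3 equiv), −20 °C; CuBr·SMe2 (10 mol%), TMSCl (2.5 equiv), then 3 (1.2 equiv), −78 → −30 °C; then 6 M HCl/THF (1:3), 40 °C, 3 h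
Reagents that add atoms: none
Why: Comins-type in situ protection of the aldehyde as a weakly directing α-amino alkoxide, directed ortho-lithiation at the position flanked by the two OMOM groups, transmetalation to magnesium and copper-catalysed, TMSCl-accelerated conjugate (1,4-) addition to the unsubstituted vinyl terminus of 3 forge the aryl–CH2 bond regioselectively, and the aqueous HCl quench hydrolyses the aminal, the silyl enol ether and both MOM acetals; no stereocentre is formed and the E-enone is kept.

**Step 5**
Reactants: 8 3,5-dihydroxy-4-[(4E)-3-oxotetradec-4-en-1-yl]benzaldehyde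
Product: 9 3,5-dihydroxy-4-[(4E)-3-oxotetradec-4-en-1-yl]benzene-1,2-dicarbaldehyde
Conditions: POCl3 (2.5 equiv), DMF (3 equiv), MeCN, −15 → 30 °C, 4 h; then H2O, 45 °C
Reagents that add atoms: N,N-dimethylformamide, CN(C)C=O; water, O
Why: Vilsmeier–Haack formylation attacks one of the two equivalent free ring positions (ortho to one OH, para to the other; the chain blocks the third), the new conjugated formyl group deactivates the ring against a second formylation, and water hydrolyses the iminium salt and any aryl formate.

**Step 6**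
Reactants: 9 3,5-dihydroxy-4-[(4E)-3-oxotetradec-4-en-1-yl]benzene-1,2-dicarbaldehyde
Product: 10 3,5-dihydroxy-6-iodo-4-[(4E)-3-oxotetradec-4-en-1-yl]benzene-1,2-dicarbaldehyde
Conditions: NIS (1.05 equiv), TFA (10 mol%), MeCN, 0 °C → rt
Reagents that add atoms: N-iodosuccinimide, O=C1CCC(=O)N1I
Why: electrophilic aromatic iodination (SEAr) at the only remaining ring C–H, still ortho/para to the two hydroxyl groups; the electron-poor enone does not react with NIS under these conditions.

**Step 7**
Reactants: 10 3,5-dihydroxy-6-iodo-4-[(4E)-3-oxotetradec-4-en-1-yl]benzene-1,2-dicarbaldehyde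
Product: 11 rac-3,5,7-trihydroxy-1-oxo-6-[(4E)-3-oxotetradec-4-en-1-yl]-1,3-dihydro-2-benzofuran-4-carbaldehyde
Conditions: Pd(OAc)2 (5 mol%), Xantphos (6 mol%), CO (1 atm), KOAc (3 equiv), DMF/H2O (9:1), 55 °C; acidic work-up (1 M HCl)
Reagents that add atoms: carbon monoxide, [C-]#[O+]; water, O
Why: palladium-catalysed hydroxycarbonylation (oxidative addition, CO insertion, hydrolysis of the acylpalladium) gives the 2-formylbenzoic acid, which closes spontaneously onto the only adjacent formyl group to the five-membered lactol (ring-chain tautomerism); C3 is racemic here and is corrected in step 8.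

**Step 8**
Reactants: 11 rac-3,5,7-trihydroxy-1-oxo-6-[(4E)-3-oxotetradec-4-en-1-yl]-1,3-dihydro-2-benzofuran-4-carbaldehyde
Product: 12 (3R)-3-[(3,4-dimethoxyphenyl)methoxy]-5,7-dihydroxy-1-oxo-6-[(4E)-3-oxotetradec-4-en-1-yl]-1,3-dihydro-2-benzofuran-4-carbaldehyde
Conditions: 3,4-dimethoxybenzyl alcohol (1.5 equiv), 3,3′-bis(2,4,6-triisopropylphenyl)-1,1′-binaphthyl-2,2′-diyl hydrogen phosphate (TRIP, 10 mol%, as the enantiomer that leads to the 3R series), 5 Å MS, toluene/CH2Cl2 (4:1), 0 °C → rt, 48 h
Reagents that add atoms: 3,4-dimethoxybenzyl alcohol, COc1ccc(CO)cc1OC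
Why: Proposed new method: a chiral phosphoric acid-catalysed enantioconvergent pseudo-esterification (O-alkyl acylal formation) of a racemic 3-hydroxyphthalide, in which the lactol equilibrates through its open formyl-acid tautomer, the alcohol adds to give a configurationally labile hemiacetal, and the bifunctional acid (P=O accepting the hemiacetal O–H, P–OH activating the carboxyl group) closes one hemiacetal enantiomer faster onto the carboxylic acid (or equally steers alcohol attack on the phthalidyl oxocarbenium–phosphate ion pair), so both C–O bonds at C3 are made under catalyst control while the sieves remove water; the closest known reaction types are chiral phosphoric acid-catalysed asymmetric acetalization and transacetalization of aldehydes, the N,O-acetalization of 3-hydroxyisoindolinones and the carbene-catalysed acylative dynamic kinetic resolution of 3-hydroxyphthalides; the required enantiomer of the phosphoric acid is assigned by a test reaction.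

**Step 9**
Reactants: 12 (3R)-3-[(3,4-dimethoxyphenyl)methoxy]-5,7-dihydroxy-1-oxo-6-[(4E)-3-oxotetradec-4-en-1-yl]-1,3-dihydro-2-benzofuran-4-carbaldehyde
Product: 13 (3R)-3,5,7-trihydroxy-1-oxo-6-[(4E)-3-oxotetradec-4-en-1-yl]-1,3-dihydro-2-benzofuran-4-carbaldehyde
Conditions: DDQ (1.3 equiv), CH2Cl2/H2O (20:1), 0 °C, 1 h; filtration, no basic wash, chromatography on acid-washed silica below 10 °C
Reagents that add atoms: none
Why: oxidative benzyl ether cleavage by DDQ (hydride abstraction at the electron-rich benzylic CH2, addition of water, collapse of the hemiacetal to 3,4-dimethoxybenzaldehyde) breaks only the O–CH2 bond, so the C3–O bonds and the (R) configuration from step 8 are retained, and the cold, amine-free, weakly acidic medium avoids ring-opening of the pseudo-acid.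

**Compound list**
1 | (2E)-dodec-2-enal | CCCCCCCCC/C=C/C=O | starting material
2 | (4E)-tetradeca-1,4-dien-3-ol (racemic) | CCCCCCCCC/C=C/C(O)C=C | intermediate
3 | (4E)-tetradeca-1,4-dien-3-one | CCCCCCCCC/C=C/C(=O)C=C | intermediate
4 | 3,5-dihydroxybenzaldehyde | O=Cc1cc(O)cc(O)c1 | starting material
5 | 3,5-bis(methoxymethoxy)benzaldehyde | COCOc1cc(C=O)cc(OCOC)c1 | intermediate
6 | lithium [4-lithio-3,5-bis(methoxymethoxy)phenyl](4-methylpiperazin-1-yl)methanolate | [Li]c1c(OCOC)cc(cc1OCOC)C(O[Li])N1CCN(C)CC1 | intermediate
7 | 3,5-bis(methoxymethoxy)-4-[(4E)-3-oxotetradec-4-en-1-yl]benzaldehyde | CCCCCCCCC/C=C/C(=O)CCc1c(OCOC)cc(C=O)cc1OCOC | intermediate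
8 | 3,5-dihydroxy-4-[(4E)-3-oxotetradec-4-en-1-yl]benzaldehyde | CCCCCCCCC/C=C/C(=O)CCc1c(O)cc(C=O)cc1O | intermediate
9 | 3,5-dihydroxy-4-[(4E)-3-oxotetradec-4-en-1-yl]benzene-1,2-dicarbaldehyde | CCCCCCCCC/C=C/C(=O)CCc1c(O)c(C=O)c(C=O)cc1O | intermediate
10 | 3,5-dihydroxy-6-iodo-4-[(4E)-3-oxotetradec-4-en-1-yl]benzene-1,2-dicarbaldehyde | CCCCCCCCC/C=C/C(=O)CCc1c(O)c(C=O)c(C=O)c(I)c1O | intermediate
11 | rac-3,5,7-trihydroxy-1-oxo-6-[(4E)-3-oxotetradec-4-en-1-yl]-1,3-dihydro-2-benzofuran-4-carbaldehyde | CCCCCCCCC/C=C/C(=O)CCc1c(O)c(C=O)c2c(c1O)C(=O)OC2O | intermediate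
12 | (3R)-3-[(3,4-dimethoxyphenyl)methoxy]-5,7-dihydroxy-1-oxo-6-[(4E)-3-oxotetradec-4-en-1-yl]-1,3-dihydro-2-benzofuran-4-carbaldehyde | CCCCCCCCC/C=C/C(=O)CCc1c(O)c(C=O)c2c(c1O)C(=O)O[C@H]2OCc1ccc(OC)c(OC)c1 | intermediate
13 | (3R)-3,5,7-trihydroxy-1-oxo-6-[(4E)-3-oxotetradec-4-en-1-yl]-1,3-dihydro-2-benzofuran-4-carbaldehyde | CCCCCCCCC/C=C/C(=O)CCc1c(O)c(C=O)c2c(c1O)C(=O)O[C@H]2O | target

**Step count and risks**
Total: 9 steps. Longest linear sequence: 8 steps (1 → 13, through steps 1, 2 and 4 to 9). The arene partner 5 is made from 4 in one step (step 3) in parallel and joins at step 4.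

Most likely to fail:

- **Step 4 (one-pot lithiation, conjugate addition, deprotection).** The risks are lithiation at C2 instead of C4, polymerisation of dienone 3, and loss of material in the telescoped acid treatment. Fallback, setting out from 5 and using dienol 2 instead of 3: the same in situ protection and lithiation to 6 is quenched with I2 (THF, −78 °C) and then with water to give 4-iodo-3,5-bis(methoxymethoxy)benzaldehyde F1. A Heck arylation of dienol 2 with F1 (Pd(OAc)2, Bu4NCl, NaHCO3, DMF, 60 °C) then gives the saturated β-aryl ketone directly, by β-hydride elimination toward the carbinol carbon and enol–ketone tautomerisation. This comes back to the route at 7, which is deprotected with aqueous HCl to 8.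

- **Step 8 (the proposed new step).** The risks are racemic background catalysis by the acidic substrate, competing acetal formation at the C4 formyl group or at the chain ketone, and low enantioselectivity. Fallback with known chemistry, setting out from 11: pseudo-esterification with 3,4-dimethoxybenzyl alcohol under an achiral acid (diphenyl phosphate, 5 Å MS, toluene) gives the racemate, that is 12 together with its mirror image (3S)-3-[(3,4-dimethoxyphenyl)methoxy]-5,7-dihydroxy-1-oxo-6-[(4E)-3-oxotetradec-4-en-1-yl]-1,3-dihydro-2-benzofuran-4-carbaldehyde F2. Preparative chiral-phase SFC delivers 12, where the route is rejoined; F2 is re-equilibrated to the racemate under the same achiral acid and alcohol (acetal exchange epimerises C3) and recycled.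

- **Step 9 (unmasking without loss of configuration).** The risks are slow hydride abstraction at an acylal-type benzyl ether, DDQ attack at the phenolic benzylic position, and partial racemisation on work-up. Fallback, setting out from 11: the step 8 conditions are run with 2-(trimethylsilyl)ethanol to give (3R)-5,7-dihydroxy-1-oxo-6-[(4E)-3-oxotetradec-4-en-1-yl]-3-[2-(trimethylsilyl)ethoxy]-1,3-dihydro-2-benzofuran-4-carbaldehyde F3. F3 is unmasked non-oxidatively with TFA/CH2Cl2 (1:4) at 0 °C by β-silyl fragmentation of the protonated ether, again without touching the C3–O bond, and the volatile by-products are removed by evaporation. This comes back to the route at 13.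

**Further compounds**
F1 | step 4 | 4-iodo-3,5-bis(methoxymethoxy)benzaldehyde | COCOc1cc(C=O)cc(OCOC)c1I
F2 | step 8 | (3S)-3-[(3,4-dimethoxyphenyl)methoxy]-5,7-dihydroxy-1-oxo-6-[(4E)-3-oxotetradec-4-en-1-yl]-1,3-dihydro-2-benzofuran-4-carbaldehyde | CCCCCCCCC/C=C/C(=O)CCc1c(O)c(C=O)c2c(c1O)C(=O)O[C@@H]2OCc1ccc(OC)c(OC)c1
F3 | step 9 | (3R)-5,7-dihydroxy-1-oxo-6-[(4E)-3-oxotetradec-4-en-1-yl]-3-[2-(trimethylsilyl)ethoxy]-1,3-dihydro-2-benzofuran-4-carbaldehyde | CCCCCCCCC/C=C/C(=O)CCc1c(O)c(C=O)c2c(c1O)C(=O)O[C@H]2OCC[Si](C)(C)C
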